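**Retrosynthetic overview**

1. The target comes from its dibenzyl ether 29 by hydrogenolysis. 29 comes from the acyclic bis(4-hydroxyphenyl) diol 25 by cutting the aryl ether bond O1–C8a of both chroman units (pyran ring C of the upper unit, pyran ring F of the lower unit), so that rings A and D are plain para-substituted phenols in the precursor.
2. Enabling feature: in each isoflavan unit the phenol oxygen at C7 is para to C4a and meta to C8a, and O1 is tied to C4a through C2–C3–C4. Oxidative dearomatisation of ring A (ring D) to the p-quinol makes C8a the β-carbon of a dienone six atoms from O1. The two carbons ortho to C4a are equivalent, so 6-exo oxa-Michael addition and loss of water can only give the 7-hydroxychroman.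
3. 25 comes from reductive opening of a temporary lactone, a 3,4-diaryl-3,4-dihydrocoumarin fused to ring E. The lactone fixes C4 (Rh-catalysed asymmetric 1,4-arylation of the coumarin) and C3 (Pd α-arylation, then kinetic protonation). Its carbonyl becomes C2H2–O1H and its ring oxygen becomes the OMe of ring E.
4. The coumarin comes from the ring E salicylaldehyde, and that from 2-[2,4-bis(benzyloxy)phenyl]acetic acid, whose side chain receives the lower C3 stereocentre and ring D by Evans alkylation.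
5. Order of ring formation: temporary lactone on ring E (made, then opened), then rings C and F together in the key step; rings A, B, D and E come in with the building blocks.

Key step: step 15

Remark: locants are chroman locants of the upper unit (O1, C2, C3, C4, C4a, C5–C8, C8a); rings are A (benzo), C (pyran), B (pendant aryl) in the upper unit and D (benzo), F (pyran), E (pendant aryl that also carries upper C4) in the lower unit; TBSO = tert-butyldimethylsilyloxy; compounds 1, 4, 7, 15 and 17 are assumed to be commercially available.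

**Step 1**
Reactants: 1 2-(2,4-dihydroxyphenyl)acetic acid
Product: 3 2-[2,4-bis(benzyloxy)phenyl]acetic acid, via benzyl ester 2 (not isolated)
Conditions: BnBr (3.5 equiv), K2CO3, DMF, 60 °C; then NaOH, MeOH/H2O, 60 °C; HCl (aq)
Reagents that add atoms: benzyl bromide BrCc1ccccc1; sodium hydroxide [Na+].[OH-]
Why: Williamson etherification benzylates both phenols and the carboxylate, and saponification of the benzyl ester in the same flask returns the acid with the two aryl benzyl ethers intact.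

**Step 2**
Reactants: 3 2-[2,4-bis(benzyloxy)phenyl]acetic acid; 4 (S)-4-benzyl-1,3-oxazolidin-2-one
Product: 6 (S)-4-benzyl-3-{2-[2,4-bis(benzyloxy)phenyl]acetyl}-1,3-oxazolidin-2-one, via mixed anhydride 5 (not isolated)
Conditions: t-BuCOCl, Et3N, THF, −20 °C; then 4, LiCl, −20 °C → rt
Reagents that add atoms: none
Why: N-acylation of the Evans oxazolidinone by the mixed pivalic anhydride under LiCl/Et3N activation is a standard imide formation that needs no strong base and tolerates the arylacetic acid.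

**Step 3**
Reactants: 6 (S)-4-benzyl-3-{2-[2,4-bis(benzyloxy)phenyl]acetyl}-1,3-oxazolidin-2-one; 7 [4-(bromomethyl)phenoxy](tert-butyl)dimethylsilane
Product: 9 (S)-4-benzyl-3-[(2S)-2-[2,4-bis(benzyloxy)phenyl]-3-(4-TBSO-phenyl)propanoyl]-1,3-oxazolidin-2-one, via sodium enolate 8 (not isolated)
Conditions: NaN(SiMe3)2, THF, −78 °C; then 7, −78 → −40 °C
Reagents that add atoms: none
Why: Evans asymmetric alkylation: the chelated Z-sodium enolate is attacked by the benzylic bromide on the face opposite the C4 benzyl group of the auxiliary, which sets the lower C3 stereocentre (S) and brings in ring D as its silyl ether.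

**Step 4**
Reactants: 9 (S)-4-benzyl-3-[(2S)-2-[2,4-bis(benzyloxy)phenyl]-3-(4-TBSO-phenyl)propanoyl]-1,3-oxazolidin-2-one
Product: 10 (2S)-2-[2,4-bis(benzyloxy)phenyl]-3-(4-TBSO-phenyl)propan-1-ol
Conditions: LiBH4, THF/H2O, 0 °C → rt
Reagents that add atoms: none
Why: Reductive removal of the Evans auxiliary with LiBH4 gives the primary alcohol (the future O1–H of the lower unit) without touching the stereocentre, the aryl silyl ether or the benzyl ethers.

**Step 5**
Reactants: 10 (2S)-2-[2,4-bis(benzyloxy)phenyl]-3-(4-TBSO-phenyl)propan-1-ol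
Product: 11 (2S)-2-[2,4-bis(benzyloxy)phenyl]-3-(4-TBSO-phenyl)propyl pivalate
Conditions: t-BuCOCl, pyridine, DMAP (cat.), CH2Cl2, 0 °C → rt
Reagents that add atoms: pivaloyl chloride CC(C)(C)C(Cl)=O
Why: Acylation of the primary alcohol gives a non-enolisable pivalate that should survive the Lewis-acid and enolate steps and is removed by the hydride reduction of step 12.

**Step 6**
Reactants: 11 (2S)-2-[2,4-bis(benzyloxy)phenyl]-3-(4-TBSO-phenyl)propyl pivalate
Product: 12 (2S)-2-[2,4-bis(benzyloxy)-5-formylphenyl]-3-(4-TBSO-phenyl)propyl pivalate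
Conditions: [Me2N=CHCl]Cl, MeCN, 0 → 45 °C; NaOAc (aq)
Reagents that add atoms: (chloromethylene)dimethyliminium chloride C[N+](C)=CCl.[Cl-]; water O
Why: Vilsmeier–Haack formylation attacks the bis(benzyloxy) ring E at its most nucleophilic free carbon (C5, para to one and ortho to the other benzyloxy group, while C3 between the two ethers is shielded), the less electron-rich ring D does not react, and the aryl iminium salt is hydrolysed on work-up.

**Step 7**
Reactants: 12 (2S)-2-[2,4-bis(benzyloxy)-5-formylphenyl]-3-(4-TBSO-phenyl)propyl pivalate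
Product: 13 (2S)-2-[2-(benzyloxy)-5-formyl-4-hydroxyphenyl]-3-(4-TBSO-phenyl)propyl pivalate
Conditions: BCl3 (1.1 equiv), CH2Cl2, −78 °C; NaHCO3 (aq)
Reagents that add atoms: none
Why: Chelation-controlled dealkylation: BCl3 bound between the aldehyde oxygen and the ortho benzyloxy oxygen cleaves only that benzyl ether, freeing the phenol needed for the lactone and leaving the para benzyl ether, the pivalate and the silyl ether.

**Step 8**
Reactants: 13 (2S)-2-[2-(benzyloxy)-5-formyl-4-hydroxyphenyl]-3-(4-TBSO-phenyl)propyl pivalate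
Product: 14 (2S)-2-[7-(benzyloxy)-2-oxo-2H-chromen-6-yl]-3-(4-TBSO-phenyl)propyl pivalate
Conditions: Ph3P=C=C=O, toluene, 110 °C
Reagents that add atoms: ketenylidenetriphenylphosphorane O=C=C=P(c1ccccc1)(c1ccccc1)c1ccccc1
Why: The phenol adds to the ketenylidene ylide to give an aryl ester-stabilised ylide that closes by intramolecular Wittig olefination onto the ortho aldehyde, a neutral coumarin synthesis that builds the temporary lactone ring on ring E.

**Step 9**
Reactants: 14 (2S)-2-[7-(benzyloxy)-2-oxo-2H-chromen-6-yl]-3-(4-TBSO-phenyl)propyl pivalate; 15 (4-TBSO-phenyl)boronic acid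
Product: 16 (2S)-2-[(4R)-7-(benzyloxy)-2-oxo-4-(4-TBSO-phenyl)-3,4-dihydro-2H-chromen-6-yl]-3-(4-TBSO-phenyl)propyl pivalate
Conditions: Rh(acac)(C2H4)2 (3 mol %), (R)-SEGPHOS (3.3 mol %), 15 (5 equiv), dioxane/H2O 10:1, 60 °C
Reagents that add atoms: none
Why: Hayashi–Miyaura rhodium-catalysed asymmetric 1,4-addition of the arylboronic acid to the coumarin: the aryl–rhodium species with (R)-SEGPHOS (the ligand enantiomer expected to give (4R)-4-arylchroman-2-ones) adds to one face of C4 and the oxa-π-allyl is protonated by water, which sets the future C4 of the upper unit with ring A attached.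

**Step 10**
Reactants: 17 2-bromo-5-methoxyphenol
Product: 18 2-(benzyloxy)-1-bromo-4-methoxybenzene
Conditions: BnBr, K2CO3, acetone, 56 °C
Reagents that add atoms: benzyl bromide BrCc1ccccc1
Why: Williamson O-benzylation of the phenol gives the ring B donor as a stable aryl bromide.

**Step 11**
Reactants: 16 (2S)-2-[(4R)-7-(benzyloxy)-2-oxo-4-(4-TBSO-phenyl)-3,4-dihydro-2H-chromen-6-yl]-3-(4-TBSO-phenyl)propyl pivalate; 18 2-(benzyloxy)-1-bromo-4-methoxybenzene
Product: 20 (2S)-2-[(3R,4R)-7-(benzyloxy)-3-[2-(benzyloxy)-4-methoxyphenyl]-2-oxo-4-(4-TBSO-phenyl)-3,4-dihydro-2H-chromen-6-yl]-3-(4-TBSO-phenyl)propyl pivalate, via chlorozinc enolate 19 (not isolated)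
Conditions: TMPZnCl·LiCl (TMP = 2,2,6,6-tetramethylpiperidide), THF, 25 °C; then 18, Pd(OAc)2 (2 mol %), SPhos (4 mol %), 50 °C; NH4Cl (aq); DBU (10 mol %), CH2Cl2, rt
Reagents that add atoms: none
Why: Palladium-catalysed α-arylation of the lactone zinc enolate (a Negishi-type coupling of a Reformatsky-like enolate) makes the C3–ring B bond, and catalytic DBU on work-up converges the product on the thermodynamically preferred, storable 3,4-trans lactone.

**Step 12**
Reactants: 20 (2S)-2-[(3R,4R)-7-(benzyloxy)-3-[2-(benzyloxy)-4-methoxyphenyl]-2-oxo-4-(4-TBSO-phenyl)-3,4-dihydro-2H-chromen-6-yl]-3-(4-TBSO-phenyl)propyl pivalate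
Product: 23 (2S,3R)-2-[2-(benzyloxy)-4-methoxyphenyl]-3-{4-(benzyloxy)-2-hydroxy-5-[(2S)-1-hydroxy-3-(4-TBSO-phenyl)propan-2-yl]phenyl}-3-(4-TBSO-phenyl)propan-1-ol, via lithium enolate 21 (not isolated), via cis-lactone 22 (not isolated)
Conditions: LiN(SiMe3)2, THF, −78 °C; AcOH (1.1 equiv), −78 °C; then i-Bu2AlH (8 equiv), −78 → 0 °C; KNaC4H4O6 (aq)
Reagents that add atoms: none
Why: In the planar C3 enolate the C4 aryl group stands pseudoaxial to avoid allylic strain with the C3 aryl group and the fused ring, so kinetic C-protonation comes from the opposite face and gives the 3,4-cis lactone (3S), which is reduced at once by i-Bu2AlH (lactone carbonyl to C2H2–O1H, ring oxygen to the ring E phenol, pivalate to the lower primary alcohol) so that C3 can no longer epimerise; the reaction types are diastereoselective kinetic protonation of an ester enolate and hydride reduction of lactones and esters.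

**Step 13**
Reactants: 23 (2S,3R)-2-[2-(benzyloxy)-4-methoxyphenyl]-3-{4-(benzyloxy)-2-hydroxy-5-[(2S)-1-hydroxy-3-(4-TBSO-phenyl)propan-2-yl]phenyl}-3-(4-TBSO-phenyl)propan-1-ol
Product: 24 (2S,3R)-2-[2-(benzyloxy)-4-methoxyphenyl]-3-{4-(benzyloxy)-5-[(2S)-1-hydroxy-3-(4-TBSO-phenyl)propan-2-yl]-2-methoxyphenyl}-3-(4-TBSO-phenyl)propan-1-ol
Conditions: Me3SiCHN2, i-Pr2NEt, MeCN/MeOH 9:1, rt
Reagents that add atoms: (trimethylsilyl)diazomethane C[Si](C)(C)C=[N+]=[N-]
Why: Me3SiCHN2 with i-Pr2NEt in methanol methylates only the acidic phenol, giving the ring E methyl ether of the target without a base strong enough to endanger the aryl silyl ethers or alkylate the primary alcohols.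

**Step 14**
Reactants: 24 (2S,3R)-2-[2-(benzyloxy)-4-methoxyphenyl]-3-{4-(benzyloxy)-5-[(2S)-1-hydroxy-3-(4-TBSO-phenyl)propan-2-yl]-2-methoxyphenyl}-3-(4-TBSO-phenyl)propan-1-ol
Product: 25 (2S,3R)-2-[2-(benzyloxy)-4-methoxyphenyl]-3-{4-(benzyloxy)-5-[(2S)-1-hydroxy-3-(4-hydroxyphenyl)propan-2-yl]-2-methoxyphenyl}-3-(4-hydroxyphenyl)propan-1-ol
Conditions: Bu4NF, THF, 0 °C; NH4Cl (aq)
Reagents that add atoms: none
Why: Fluoride cleaves both aryl silyl ethers and leaves the benzyl ethers, unmasking the two para-alkylphenol rings A and D required for the key step.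

**Step 15**
Reactants: 25 (2S,3R)-2-[2-(benzyloxy)-4-methoxyphenyl]-3-{4-(benzyloxy)-5-[(2S)-1-hydroxy-3-(4-hydroxyphenyl)propan-2-yl]-2-methoxyphenyl}-3-(4-hydroxyphenyl)propan-1-ol
Product: 29 (3S,4R)-4-{4-(benzyloxy)-5-[(3S)-7-hydroxy-3,4-dihydro-2H-chromen-3-yl]-2-methoxyphenyl}-3-[2-(benzyloxy)-4-methoxyphenyl]-3,4-dihydro-2H-chromen-7-ol, via bis-peroxyquinol 26 (not isolated), via bis-quinol 27 (not isolated), via bis-oxa-Michael adduct 28 (not isolated)
Conditions: Oxone (2KHSO5·KHSO4·K2SO4), NaHCO3, MeCN/H2O, rt, dark; Na2S2O3; then TsOH·H2O (to pH 1–2), 40 °C, same flask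
Reagents that add atoms: none
Why: Singlet oxygen released from KHSO5/NaHCO3 adds across C4a and C7 of each phenolate ring (rings A and D) to give the para-hydroperoxy dienones 26, which thiosulfate reduces to the p-quinols 27; under acid each tethered primary hydroxyl then adds to a dienone β-carbon (oxa-Michael), forming O1–C8a and closing the pyran ring (28), and the tertiary, doubly allylic C4a–OH ionises to an arenium ion that loses H8a to give the 7-hydroxychroman. The closest known reaction types are the Oxone dearomatisation of para-alkylphenols to p-quinols with intramolecular oxa-Michael addition of a side-chain alcohol, and the dehydrative rearomatisation of quinol conjugate adducts to meta-functionalised phenols. Rings C and F both close in the 6-exo-trig mode, the hydroxyl attacking an enone carbon whose double bond lies outside the forming pyran ring. No stereocentre is set: C4a and C8a are stereogenic only in the cis-fused adducts 28 and become planar again, while C3, C4 and the lower C3 carry no acidic or ionisable hydrogen under these conditions and pass through unchanged. The step needs chemoselective oxidation of the two free phenol rings (all other oxygens are ethers, and phenolates react with singlet oxygen far faster than alkoxyarenes) and delivery of the new oxygen from outside to C4a, which the singlet-oxygen mode secures where phenoxenium-type oxidants would let O1 attack C4a (spiro-ether) or form the quinone methide at C4. Positional selectivity is not required, because the two carbons ortho to C4a are equivalent in a para-substituted phenol and either leads to the same chroman.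

**Step 16**
Reactants: 29 (3S,4R)-4-{4-(benzyloxy)-5-[(3S)-7-hydroxy-3,4-dihydro-2H-chromen-3-yl]-2-methoxyphenyl}-3-[2-(benzyloxy)-4-methoxyphenyl]-3,4-dihydro-2H-chromen-7-ol
Product: 30 (3S,4R)-4-{4-hydroxy-5-[(3S)-7-hydroxy-3,4-dihydro-2H-chromen-3-yl]-2-methoxyphenyl}-3-(2-hydroxy-4-methoxyphenyl)-3,4-dihydro-2H-chromen-7-ol (CNP0152030.1)
Conditions: H2 (1 atm), palladium on carbon (Pd/C, 10 %), EtOAc/MeOH, rt
Reagents that add atoms: none
Why: Hydrogenolysis over palladium on carbon removes the two aryl benzyl ethers under neutral conditions and leaves the chroman C–O bonds, the methyl ethers and the three stereocentres untouched.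

**Compound list**

1 | 2-(2,4-dihydroxyphenyl)acetic acid | OC(=O)Cc1ccc(O)cc1O | starting material
2 | benzyl 2-[2,4-bis(benzyloxy)phenyl]acetate | O=C(Cc1ccc(OCc2ccccc2)cc1OCc1ccccc1)OCc1ccccc1 | intermediate
3 | 2-[2,4-bis(benzyloxy)phenyl]acetic acid | OC(=O)Cc1ccc(OCc2ccccc2)cc1OCc1ccccc1 | intermediate
4 | (S)-4-benzyl-1,3-oxazolidin-2-one | O=C1OC[C@H](Cc2ccccc2)N1 | starting material
5 | 2-[2,4-bis(benzyloxy)phenyl]acetic pivalic anhydride | CC(C)(C)C(=O)OC(=O)Cc1ccc(OCc2ccccc2)cc1OCc1ccccc1 | intermediate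
6 | (S)-4-benzyl-3-{2-[2,4-bis(benzyloxy)phenyl]acetyl}-1,3-oxazolidin-2-one | O=C(Cc1ccc(OCc2ccccc2)cc1OCc1ccccc1)N1C(=O)OC[C@@H]1Cc1ccccc1 | intermediate
7 | [4-(bromomethyl)phenoxy](tert-butyl)dimethylsilane | BrCc1ccc(O[Si](C)(C)C(C)(C)C)cc1 | starting material
8 | sodium Z-enolate of 6 | [Na+].[O-]/C(=C\c1ccc(OCc2ccccc2)cc1OCc1ccccc1)N1C(=O)OC[C@@H]1Cc1ccccc1 | intermediate
9 | (S)-4-benzyl-3-[(2S)-2-[2,4-bis(benzyloxy)phenyl]-3-(4-TBSO-phenyl)propanoyl]-1,3-oxazolidin-2-one | O=C([C@@H](Cc1ccc(O[Si](C)(C)C(C)(C)C)cc1)c1ccc(OCc2ccccc2)cc1OCc1ccccc1)N1C(=O)OC[C@@H]1Cc1ccccc1 | intermediate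
10 | (2S)-2-[2,4-bis(benzyloxy)phenyl]-3-(4-TBSO-phenyl)propan-1-ol | OC[C@@H](Cc1ccc(O[Si](C)(C)C(C)(C)C)cc1)c1ccc(OCc2ccccc2)cc1OCc1ccccc1 | intermediate
11 | (2S)-2-[2,4-bis(benzyloxy)phenyl]-3-(4-TBSO-phenyl)propyl pivalate | CC(C)(C)C(=O)OC[C@@H](Cc1ccc(O[Si](C)(C)C(C)(C)C)cc1)c1ccc(OCc2ccccc2)cc1OCc1ccccc1 | intermediate
12 | (2S)-2-[2,4-bis(benzyloxy)-5-formylphenyl]-3-(4-TBSO-phenyl)propyl pivalate | CC(C)(C)C(=O)OC[C@@H](Cc1ccc(O[Si](C)(C)C(C)(C)C)cc1)c1cc(C=O)c(OCc2ccccc2)cc1OCc1ccccc1 | intermediate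
13 | (2S)-2-[2-(benzyloxy)-5-formyl-4-hydroxyphenyl]-3-(4-TBSO-phenyl)propyl pivalate | CC(C)(C)C(=O)OC[C@@H](Cc1ccc(O[Si](C)(C)C(C)(C)C)cc1)c1cc(C=O)c(O)cc1OCc1ccccc1 | intermediate
14 | (2S)-2-[7-(benzyloxy)-2-oxo-2H-chromen-6-yl]-3-(4-TBSO-phenyl)propyl pivalate | CC(C)(C)C(=O)OC[C@@H](Cc1ccc(O[Si](C)(C)C(C)(C)C)cc1)c1cc2C=CC(=O)Oc2cc1OCc1ccccc1 | intermediate
15 | (4-TBSO-phenyl)boronic acid | OB(O)c1ccc(O[Si](C)(C)C(C)(C)C)cc1 | starting material
16 | (2S)-2-[(4R)-7-(benzyloxy)-2-oxo-4-(4-TBSO-phenyl)-3,4-dihydro-2H-chromen-6-yl]-3-(4-TBSO-phenyl)propyl pivalate | CC(C)(C)C(=O)OC[C@@H](Cc1ccc(O[Si](C)(C)C(C)(C)C)cc1)c1cc2[C@@H](c3ccc(O[Si](C)(C)C(C)(C)C)cc3)CC(=O)Oc2cc1OCc1ccccc1 | intermediate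
17 | 2-bromo-5-methoxyphenol | COc1ccc(Br)c(O)c1 | starting material
18 | 2-(benzyloxy)-1-bromo-4-methoxybenzene | COc1ccc(Br)c(OCc2ccccc2)c1 | intermediate
19 | chlorozinc enolate of 16 | CC(C)(C)C(=O)OC[C@@H](Cc1ccc(O[Si](C)(C)C(C)(C)C)cc1)c1cc2[C@@H](c3ccc(O[Si](C)(C)C(C)(C)C)cc3)C=C(O[Zn]Cl)Oc2cc1OCc1ccccc1 | intermediate
20 | (2S)-2-[(3R,4R)-7-(benzyloxy)-3-[2-(benzyloxy)-4-methoxyphenyl]-2-oxo-4-(4-TBSO-phenyl)-3,4-dihydro-2H-chromen-6-yl]-3-(4-TBSO-phenyl)propyl pivalate (3,4-trans lactone) | CC(C)(C)C(=O)OC[C@@H](Cc1ccc(O[Si](C)(C)C(C)(C)C)cc1)c1cc2[C@@H](c3ccc(O[Si](C)(C)C(C)(C)C)cc3)[C@H](c3ccc(OC)cc3OCc3ccccc3)C(=O)Oc2cc1OCc1ccccc1 | intermediate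
21 | lithium enolate of 20 | CC(C)(C)C(=O)OC[C@@H](Cc1ccc(O[Si](C)(C)C(C)(C)C)cc1)c1cc2[C@@H](c3ccc(O[Si](C)(C)C(C)(C)C)cc3)C(c3ccc(OC)cc3OCc3ccccc3)=C([O-])Oc2cc1OCc1ccccc1.[Li+] | intermediate
22 | (3S,4R) epimer of 20 (3,4-cis lactone) | CC(C)(C)C(=O)OC[C@@H](Cc1ccc(O[Si](C)(C)C(C)(C)C)cc1)c1cc2[C@@H](c3ccc(O[Si](C)(C)C(C)(C)C)cc3)[C@@H](c3ccc(OC)cc3OCc3ccccc3)C(=O)Oc2cc1OCc1ccccc1 | intermediate
23 | (2S,3R)-2-[2-(benzyloxy)-4-methoxyphenyl]-3-{4-(benzyloxy)-2-hydroxy-5-[(2S)-1-hydroxy-3-(4-TBSO-phenyl)propan-2-yl]phenyl}-3-(4-TBSO-phenyl)propan-1-ol | COc1ccc([C@@H](CO)[C@H](c2ccc(O[Si](C)(C)C(C)(C)C)cc2)c2cc([C@@H](CO)Cc3ccc(O[Si](C)(C)C(C)(C)C)cc3)c(OCc3ccccc3)cc2O)c(OCc2ccccc2)c1 | intermediate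
24 | (2S,3R)-2-[2-(benzyloxy)-4-methoxyphenyl]-3-{4-(benzyloxy)-5-[(2S)-1-hydroxy-3-(4-TBSO-phenyl)propan-2-yl]-2-methoxyphenyl}-3-(4-TBSO-phenyl)propan-1-ol | COc1ccc([C@@H](CO)[C@H](c2ccc(O[Si](C)(C)C(C)(C)C)cc2)c2cc([C@@H](CO)Cc3ccc(O[Si](C)(C)C(C)(C)C)cc3)c(OCc3ccccc3)cc2OC)c(OCc2ccccc2)c1 | intermediate
25 | (2S,3R)-2-[2-(benzyloxy)-4-methoxyphenyl]-3-{4-(benzyloxy)-5-[(2S)-1-hydroxy-3-(4-hydroxyphenyl)propan-2-yl]-2-methoxyphenyl}-3-(4-hydroxyphenyl)propan-1-ol | COc1ccc([C@@H](CO)[C@H](c2ccc(O)cc2)c2cc([C@@H](CO)Cc3ccc(O)cc3)c(OCc3ccccc3)cc2OC)c(OCc2ccccc2)c1 | intermediate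
26 | bis-peroxyquinol: 25 with each 4-hydroxyphenyl ring turned into a 1-hydroperoxy-4-oxocyclohexa-2,5-dien-1-yl group | COc1ccc([C@@H](CO)[C@H](C2(OO)C=CC(=O)C=C2)c2cc([C@@H](CO)CC3(OO)C=CC(=O)C=C3)c(OCc3ccccc3)cc2OC)c(OCc2ccccc2)c1 | intermediate
27 | bis-quinol: 25 with each 4-hydroxyphenyl ring turned into a 1-hydroxy-4-oxocyclohexa-2,5-dien-1-yl group | COc1ccc([C@@H](CO)[C@H](C2(O)C=CC(=O)C=C2)c2cc([C@@H](CO)CC3(O)C=CC(=O)C=C3)c(OCc3ccccc3)cc2OC)c(OCc2ccccc2)c1 | intermediate
28 | bis-oxa-Michael adduct: each quinol closed to a cis-fused 4a-hydroxy-2,3,4,4a,8,8a-hexahydro-7H-chromen-7-one (the transient ring-fusion centres C4a and C8a are left unspecified) | COc1ccc([C@H]2COC3CC(=O)C=CC3(O)[C@@H]2c2cc([C@H]3COC4CC(=O)C=CC4(O)C3)c(OCc3ccccc3)cc2OC)c(OCc2ccccc2)c1 | intermediate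
29 | (3S,4R)-4-{4-(benzyloxy)-5-[(3S)-7-hydroxy-3,4-dihydro-2H-chromen-3-yl]-2-methoxyphenyl}-3-[2-(benzyloxy)-4-methoxyphenyl]-3,4-dihydro-2H-chromen-7-ol | COc1ccc([C@H]2COc3cc(O)ccc3[C@@H]2c2cc([C@H]3COc4cc(O)ccc4C3)c(OCc3ccccc3)cc2OC)c(OCc2ccccc2)c1 | intermediate
30 | (3S,4R)-4-{4-hydroxy-5-[(3S)-7-hydroxy-3,4-dihydro-2H-chromen-3-yl]-2-methoxyphenyl}-3-(2-hydroxy-4-methoxyphenyl)-3,4-dihydro-2H-chromen-7-ol | COc1ccc([C@H]2COc3cc(O)ccc3[C@@H]2c2cc([C@H]3COc4cc(O)ccc4C3)c(O)cc2OC)c(O)c1 | target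

**Step count and risks**

Total step count: 16. Longest linear sequence: 15 steps (steps 1–9 and 11–16; step 10 is a one-step side branch).

Steps most likely to fail:

**Step 15.** Under acid, heterolysis of the C4–C4a bond of the upper quinol (loss of the ring E-stabilised benzylic cation) or a dienone–phenol 1,2-shift may outrun oxa-Michael addition, and the double cascade may stop after one ring. The fallback forms the same O1–C8a bonds through arynes and sets out from 25. Amine-directed ortho-bromination of the two phenols (NBS, i-Pr2NH cat., CH2Cl2, 0 °C) should give the dibromide F1, and MOMCl/K2CO3 in acetone its bis(methoxymethyl) ether F2. With excess LiN(i-Pr)2 in THF (−78 °C → rt), dehydrobromination generates in each ring the 3-alkoxyaryne between C8 and C8a. The tethered lithium alkoxide adds at C8a, the aryne carbon distal to the alkoxy group and the only one that gives a six-membered ring, and the aryl anion at C8 is protonated on work-up to give the bis(methoxymethyl) ether F3. HCl in MeOH at rt removes the acetals and the route is rejoined at 29.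

**Step 12.** Facial selectivity of the kinetic protonation may be insufficient, or the cis-lactone may re-epimerise through its enolate before it is reduced. The fallback replaces kinetic control by equilibration and separation in the open chain and sets out from 20. Methanolysis of the lactone (MeOH, Et3N cat., CH2Cl2) with in situ methylation of the liberated ring E phenol by Me3SiCHN2 should give the methyl (2R,3R)-ester F4. DBU (or the stronger guanidine TBD) in toluene at 80 °C equilibrates the acidic C2–H of this α-aryl ester. The methyl (2S,3R)-ester F5 is separated by chromatography and F4 is resubmitted. Reduction of F5 with i-Bu2AlH (ester and pivalate) rejoins the route at 24.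

**Step 11.** The hindered zinc enolate may fail to couple with the ortho-substituted aryl bromide (slow transmetalation or reductive elimination, protonation of the enolate, or fragmentation of the aryl ester enolate to a ketene). The fallback inverts the polarity of ring B and sets out from 18 and 16. Bromine–lithium exchange on 18 (n-BuLi, THF, −78 °C) and B(Oi-Pr)3 should give the boronic acid F6, which with MesI(OAc)2/BF3·OEt2 and then NaOTf gives the aryl(mesityl)iodonium triflate F7. Lactone 16 is converted with LiN(SiMe3)2 and t-BuMe2SiCl at −78 °C into the silyl ketene acetal F8. Copper-catalysed electrophilic arylation of F8 with F7 (Cu(OTf)2, 10 mol %, CH2Cl2, rt; the unhindered aryl is transferred in preference to mesityl), followed by DBU on work-up, rejoins the route at 20.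

**Further compounds**

F1 | step 15 | dibromide of 25, each 4-hydroxyphenyl ring brominated ortho to OH (3-bromo-4-hydroxyphenyl) | COc1ccc([C@@H](CO)[C@H](c2ccc(O)c(Br)c2)c2cc([C@@H](CO)Cc3ccc(O)c(Br)c3)c(OCc3ccccc3)cc2OC)c(OCc2ccccc2)c1
F2 | step 15 | bis(methoxymethyl) ether of F1 | COc1ccc([C@@H](CO)[C@H](c2ccc(OCOC)c(Br)c2)c2cc([C@@H](CO)Cc3ccc(OCOC)c(Br)c3)c(OCc3ccccc3)cc2OC)c(OCc2ccccc2)c1
F3 | step 15 | bis(methoxymethyl) ether of 29 (both 7-hydroxyl groups as OCH2OCH3) | COc1ccc([C@H]2COc3cc(OCOC)ccc3[C@@H]2c2cc([C@H]3COc4cc(OCOC)ccc4C3)c(OCc3ccccc3)cc2OC)c(OCc2ccccc2)c1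
F4 | step 12 | methyl (2R,3R)-2-[2-(benzyloxy)-4-methoxyphenyl]-3-{4-(benzyloxy)-2-methoxy-5-[(2S)-1-(pivaloyloxy)-3-(4-TBSO-phenyl)propan-2-yl]phenyl}-3-(4-TBSO-phenyl)propanoate | COc1ccc([C@H](C(=O)OC)[C@H](c2ccc(O[Si](C)(C)C(C)(C)C)cc2)c2cc([C@@H](COC(=O)C(C)(C)C)Cc3ccc(O[Si](C)(C)C(C)(C)C)cc3)c(OCc3ccccc3)cc2OC)c(OCc2ccccc2)c1
F5 | step 12 | methyl (2S,3R)-2-[2-(benzyloxy)-4-methoxyphenyl]-3-{4-(benzyloxy)-2-methoxy-5-[(2S)-1-(pivaloyloxy)-3-(4-TBSO-phenyl)propan-2-yl]phenyl}-3-(4-TBSO-phenyl)propanoate | COc1ccc([C@@H](C(=O)OC)[C@H](c2ccc(O[Si](C)(C)C(C)(C)C)cc2)c2cc([C@@H](COC(=O)C(C)(C)C)Cc3ccc(O[Si](C)(C)C(C)(C)C)cc3)c(OCc3ccccc3)cc2OC)c(OCc2ccccc2)c1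
F6 | step 11 | [2-(benzyloxy)-4-methoxyphenyl]boronic acid | COc1ccc(B(O)O)c(OCc2ccccc2)c1
F7 | step 11 | [2-(benzyloxy)-4-methoxyphenyl](2,4,6-trimethylphenyl)iodonium trifluoromethanesulfonate | COc1ccc([I+]c2c(C)cc(C)cc2C)c(OCc2ccccc2)c1.[O-]S(=O)(=O)C(F)(F)F
F8 | step 11 | tert-butyldimethylsilyl ketene acetal of 16 | CC(C)(C)C(=O)OC[C@@H](Cc1ccc(O[Si](C)(C)C(C)(C)C)cc1)c1cc2[C@@H](c3ccc(O[Si](C)(C)C(C)(C)C)cc3)C=C(O[Si](C)(C)C(C)(C)C)Oc2cc1OCc1ccccc1
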